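All runs are calculated for substances that don't exist, and the scatter is random.

- The vessel is closed, stirred and of constant volume, so count everything in percent of the charge.

| setting | south-west | north-east | alder | ash |
|---|---|---|---|---|
| substrate | 13 mM | 30 mM | 20 mM | 20 mM |
| temperature | −25 °C | −10 °C |  |  |
| remark | run made earlier | run made earlier | at 0 °C until 8.0 d, from then on at −20 °C | at −20 °C throughout |
| time |  |  | 15 d | 15 d |

| run | time / d | target / % |
|---|---|---|
| south-west | 3.00 | 0.8 |
| south-west | 8.00 | 3.8 |
| south-west | 15.0 | 6.1 |
| south-west | 20.0 | 8.9 |
| south-west | 30.0 | 13.4 |
| north-east | 1.04 | 6.7 |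
| north-east | 2.08 | 12.7 |
| north-east | 4.00 | 22.9 |
| north-east | 8.00 | 40.0 |
| north-east | 15.0 | 60.1 |

(standard deviation of a reading: 0.3 percentage points)

* the winner by amount of target, in percent of the substrate charged; "neither" if no more than 2 percentage points parts them (alder / ash / neither)
* how much target is there at the end, in percent of the substrate charged: alder
* how much target is there at the end, in percent of the substrate charged: ash



- Before reading any number, take target as y = P(1 − exp(−kt)), with P its ceiling, k a first-order rate constant and t the time.
- The charge cancels from this form, so leave it aside.
- At low conversion the readings fix the product Pk, so in ash an error in P is largely taken back by k, whereas alder, if it comes close to its ceiling, follows P itself.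
- For ash, y moves nearly in proportion to k at −20 °C, so that k must be good.
- For alder, k at 0 °C acts through the substrate remainder, which falls one power of ten per unit of D = kt/2.3, so a large D forgives errors in k.
- The temperature −20 °C lies between the runs at −25 °C and −10 °C, and 0 °C lies 10.0 K above the warmer run, so the number to know is z, the temperature rise that multiplies k by 10 (the z-value of heat sterilisation).
- In the north-east run, y goes from 22.9% to 40.0% as time doubles, which gives k = 0.0730 d⁻¹ and P = 90.4%. P rests on a difference of 5.8 percentage points, so it carries about 11.6% relative error.
- The last south-west reading with this P gives k = 0.00535 d⁻¹, so z = 13.2 K.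
- Stepping by z gives k = 0.417 d⁻¹ at 0 °C and 0.0128 d⁻¹ at −20 °C.
- My reckoning for ash is 15.8%.
- In alder, the warm stage gives D = 1.45 and the cold stage adds 0.0389, so my reckoning is 87.5%, ahead of ash by more than 2 points.
- The forecast names alder, with 82% (65% to 93%) for alder and 16% (13.5% to 19%) for ash: “The 7 d at −20 °C adds little”.
- The flasks give alder as winner, with 85.6% for alder and 15.7% for ash.

    substrate → target (k = 0.0140 h⁻¹, Ea = 97.0 kJ mol⁻¹)
    substrate → side product (k = 0.00160 h⁻¹, Ea = 91.0 kJ mol⁻¹)
    (constants at 0 °C)

- Take away the difference in temperature programme by running ash on alder's programme: target goes from 15.7% to 85.6%, so that difference is the main reason for the low figure in ash. The 20.0 K between the stages is 1.52 steps of z, a factor of 32.7 in k.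
- Read alder at 4.0 d: z gives 73.3%, and the flask gives 69.7%.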